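**Retrosynthetic overview**

1. Target 16 ← selective saponification of dimethyl ester 15 ← SN1 ring closure (C13–O) of diol 14 ← vinyl addition to hydroxy ketone 13.
2. Key disconnection: the C9–C10 bond (with C8–O) of 13, opened to the acyclic triene keto diester 11. One hydrogen-atom-transfer-initiated radical–polar-crossover bicyclisation builds the cyclohexane and sets C8, C9 and C10 from the single stereocentre C5.
3. 11 ← alkyne 8 (Markovnikov borylation, Suzuki coupling with methyl bromoacetate) ← aldehyde 7 (Ohira–Bestmann).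
4. C4–C5 bond of 7: enantioselective radical α-alkylation of aldehyde 5 with methyl 2-bromo-2-methylpropanoate.
5. 5 ← hex-5-yn-1-ol, Me3Al and but-3-en-2-one (carboalumination, conjugate addition, oxidation). Ring order: cyclohexane first (step 6), oxygen ring closed last at C13–O (step 8).

Assumption: atoms are referred to by labdane-type numbers (C5, C8, C9, C10 on the cyclohexane; C13 carries the vinyl group); the four starting materials and all catalysts are taken as commercial.

**Route**

Step 1
Reactants: 1 hex-5-yn-1-ol; 2 but-3-en-2-one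
Product: 4 (5E)-10-hydroxy-6-methyldec-5-en-2-one, via alkenylalane 3 (not isolated)
Conditions: Me3Al (3 equiv), Cp2ZrCl2 (20 mol%), CH2Cl2, 0 °C to rt; volatiles removed; THF, CuTC (10 mol%), 2, −30 °C; aq. NH4Cl/Rochelle salt
Reagents that add atoms: trimethylaluminium, C[Al](C)C
Why: Negishi Zr-catalysed syn-carboalumination puts the methyl on the internal alkyne carbon and aluminium on the terminus, and Cu-catalysed 1,4-addition of the alkenylalane to the enone proceeds with retention, which fixes the E-trisubstituted alkene; no stereocentre is formed.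

Step 2
Reactants: 4 (5E)-10-hydroxy-6-methyldec-5-en-2-one
Product: 5 (5E)-5-methyl-9-oxodec-5-enal
Conditions: TEMPO (10 mol%), PhI(OAc)2 (1.1 equiv), CH2Cl2, rt
Reagents that add atoms: none
Why: TEMPO/PhI(OAc)2 oxidation of the primary alcohol stops at the aldehyde and leaves the ketone and alkene untouched; no stereocentre is formed.

Step 3
Reactants: 5 (5E)-5-methyl-9-oxodec-5-enal; 6 methyl 2-bromo-2-methylpropanoate
Product: 7 methyl (3R,6E)-3-formyl-2,2,6-trimethyl-10-oxoundec-6-enoate
Conditions: (2R,5S)-2-tert-butyl-3,5-dimethylimidazolidin-4-one·TfOH (20 mol%; the enantiomer that gives the R aldehyde), fac-Ir(ppy)3 (1 mol%), 2,6-lutidine (2 equiv), DMF, blue LEDs, 5 °C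
Reagents that add atoms: none
Why: Proposed new method: the photocatalyst reduces the tertiary α-bromo ester to the electrophilic radical •CMe2CO2Me, which adds to the electron-rich E-enamine of 5 on the face left open by the tert-butyl group of the catalyst (sets C5, R in 7), and the α-amino radical is oxidised to the iminium and hydrolysed; the closest known reaction is the photoredox organocatalytic α-alkylation of aldehydes with α-bromo carbonyl compounds, here extended to an unactivated tertiary α-bromo ester.

Step 4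
Reactants: 7 methyl (3R,6E)-3-formyl-2,2,6-trimethyl-10-oxoundec-6-enoate
Product: 8 methyl (3S,6E)-3-ethynyl-2,2,6-trimethyl-10-oxoundec-6-enoate
Conditions: dimethyl (1-diazo-2-oxopropyl)phosphonate (1.3 equiv), K2CO3 (2 equiv), MeOH, 0 °C to rt
Reagents that add atoms: dimethyl (1-diazo-2-oxopropyl)phosphonate, COP(=O)(OC)C(=[N+]=[N-])C(C)=O
Why: Ohira–Bestmann (Seyferth–Gilbert) homologation converts CHO into C≡CH under mild carbonate conditions, and the α-centre next to a quaternary carbon is not enolised, so its configuration is kept (the label changes from R to S only through the CIP priorities).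

Step 5
Reactants: 8 methyl (3S,6E)-3-ethynyl-2,2,6-trimethyl-10-oxoundec-6-enoate; 9 methyl bromoacetate
Product: 11 dimethyl (3S)-2,2-dimethyl-4-methylidene-3-[(3E)-3-methyl-7-oxooct-3-en-1-yl]hexanedioate, via alkenylboronate 10 (not isolated)
Conditions: (SIMes)CuCl (5 mol%), NaOt-Bu (5 mol%), B2pin2 (1.1 equiv), MeOH (2 equiv), THF, −15 °C to rt; then Pd(OAc)2 (5 mol%), P(1-naphthyl)3 (15 mol%), K3PO4 (3 equiv), H2O, 9, rt
Reagents that add atoms: none
Why: NHC–copper-catalysed protoboration of the terminal alkyne with an N-aryl NHC places boron on the internal carbon, and Suzuki–Miyaura coupling of this 1,1-disubstituted alkenylboronate with the α-bromo ester gives the β,γ-unsaturated ester without touching C5.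

Step 6
Reactants: 11 dimethyl (3S)-2,2-dimethyl-4-methylidene-3-[(3E)-3-methyl-7-oxooct-3-en-1-yl]hexanedioate
Product: 13 methyl 2-[(1S,2R,3S,4S)-4-hydroxy-2-(2-methoxy-2-oxoethyl)-2,4-dimethyl-3-(3-oxobutyl)cyclohexyl]-2-methylpropanoate, via bicyclic enol ether 12 (not isolated)
Conditions: Co(salen) (5 mol%), 1-fluoro-2,4,6-trimethylpyridinium triflate (1.5 equiv), PhSiH3 (1.2 equiv), PhCF3/HFIP 4:1, 0.01 M, 0 °C; then 1 M HCl, THF, rt
Reagents that add atoms: water, O
Why: Proposed new method: Co–H hydrogen-atom transfer to the 1,1-disubstituted alkene gives the tertiary C10 radical, which closes 6-endo onto the E-trisubstituted alkene through a chair with the CMe2CO2Me group on C5 and the C11 chain on C9 equatorial (sets C9, and C10 with Me axial and CH2CO2Me equatorial), and the tertiary C8 radical is then oxidised and captured on its equatorial face by the ketone oxygen (sets C8) to give enol ether 12, hydrolysed to 13; the closest known reactions are Co(salen)/N-fluoropyridinium MHAT-initiated polyene bicyclisations and MHAT hydroalkoxylation, and the Me-versus-CH2CO2Me choice at C10 rests only on the larger branch taking the pseudo-equatorial site, so it may be poorly selective, with the C10 epimer removed by chromatography at 13.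

Step 7
Reactants: 13 methyl 2-[(1S,2R,3S,4S)-4-hydroxy-2-(2-methoxy-2-oxoethyl)-2,4-dimethyl-3-(3-oxobutyl)cyclohexyl]-2-methylpropanoate
Product: 14 methyl 2-[(1S,2R,3S,4S)-4-hydroxy-3-(3-hydroxy-3-methylpent-4-en-1-yl)-2-(2-methoxy-2-oxoethyl)-2,4-dimethylcyclohexyl]-2-methylpropanoate (both epimers at the new carbinol carbon)
Conditions: CH2=CHMgBr (3 equiv), CeCl3 (3 equiv), THF, −78 °C; aq. NH4Cl
Reagents that add atoms: vinylmagnesium bromide, C=C[Mg]Br
Why: organocerium 1,2-addition takes the methyl ketone in preference to the two esters (the tertiary alkoxide is a spectator), and the roughly 1:1 epimer mixture at C13 is acceptable because C13 is set again in step 8.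

Step 8
Reactants: 14 methyl 2-[(1S,2R,3S,4S)-4-hydroxy-3-(3-hydroxy-3-methylpent-4-en-1-yl)-2-(2-methoxy-2-oxoethyl)-2,4-dimethylcyclohexyl]-2-methylpropanoate (both epimers)
Product: 15 methyl 2-[(2R,4aS,5R,6S,8aS)-2-ethenyl-5-(2-methoxy-2-oxoethyl)-2,5,8a-trimethyl-3,4,4a,5,6,7,8,8a-octahydro-2H-chromen-6-yl]-2-methylpropanoate
Conditions: FSO3H (5 equiv), i-PrNO2, −78 °C, 15 min; Et3N quench
Reagents that add atoms: none
Why: low-temperature superacid ionisation of the tertiary allylic alcohol gives one C13 allyl cation from both epimers, and the equatorial C8–OH captures it through a chair that leaves the vinyl group axial and cis to the C8 methyl (sets C13); this is the SN1 cycloetherification reported, as far as I recall (about 9:1), to convert the sclareol diol mainly into the 13-epi-manoyl oxide series.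

Step 9
Reactants: 15 methyl 2-[(2R,4aS,5R,6S,8aS)-2-ethenyl-5-(2-methoxy-2-oxoethyl)-2,5,8a-trimethyl-3,4,4a,5,6,7,8,8a-octahydro-2H-chromen-6-yl]-2-methylpropanoate
Product: 16 2-[(2R,4aS,5R,6S,8aS)-2-ethenyl-6-(1-methoxy-2-methyl-1-oxopropan-2-yl)-2,5,8a-trimethyl-3,4,4a,5,6,7,8,8a-octahydro-2H-chromen-5-yl]acetic acid
Conditions: LiOH·H2O (3 equiv), THF/MeOH/H2O, rt; then 1 M HCl to pH 4, 0 °C
Reagents that add atoms: lithium hydroxide, [Li+].[OH-]
Why: saponification cleaves the CH2CO2Me ester far faster than the α,α-dimethyl (pivalate-like) ester, so only the acetic acid arm is freed; no stereocentre is touched.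

**Compound list**

1 | hex-5-yn-1-ol | C#CCCCCO | starting material
2 | but-3-en-2-one | C=CC(C)=O | starting material
3 | [(1E)-6-(dimethylalumanyloxy)-2-methylhex-1-en-1-yl]dimethylalumane | C[Al](C)/C=C(\C)CCCCO[Al](C)C | intermediate (not isolated)
4 | (5E)-10-hydroxy-6-methyldec-5-en-2-one | CC(=O)CC/C=C(\C)CCCCO | intermediate
5 | (5E)-5-methyl-9-oxodec-5-enal | O=CCCC/C(C)=C/CCC(C)=O | intermediate
6 | methyl 2-bromo-2-methylpropanoate | COC(=O)C(C)(C)Br | starting material
7 | methyl (3R,6E)-3-formyl-2,2,6-trimethyl-10-oxoundec-6-enoate | O=C[C@@H](C(C)(C)C(=O)OC)CC/C(C)=C/CCC(C)=O | intermediate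
8 | methyl (3S,6E)-3-ethynyl-2,2,6-trimethyl-10-oxoundec-6-enoate | C#C[C@@H](C(C)(C)C(=O)OC)CC/C(C)=C/CCC(C)=O | intermediate
9 | methyl bromoacetate | COC(=O)CBr | starting material
10 | methyl (3S,6E)-2,2,6-trimethyl-10-oxo-3-[1-(4,4,5,5-tetramethyl-1,3,2-dioxaborolan-2-yl)ethenyl]undec-6-enoate | C=C(B1OC(C)(C)C(C)(C)O1)[C@@H](C(C)(C)C(=O)OC)CC/C(C)=C/CCC(C)=O | intermediate (not isolated)
11 | dimethyl (3S)-2,2-dimethyl-4-methylidene-3-[(3E)-3-methyl-7-oxooct-3-en-1-yl]hexanedioate | C=C(CC(=O)OC)[C@@H](C(C)(C)C(=O)OC)CC/C(C)=C/CCC(C)=O | intermediate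
12 | methyl 2-[(4aS,5R,6S,8aS)-5-(2-methoxy-2-oxoethyl)-2,5,8a-trimethyl-4a,5,6,7,8,8a-hexahydro-4H-chromen-6-yl]-2-methylpropanoate | CC1=CC[C@H]2[C@](C)(CC(=O)OC)[C@@H](C(C)(C)C(=O)OC)CC[C@]2(C)O1 | intermediate (not isolated)
13 | methyl 2-[(1S,2R,3S,4S)-4-hydroxy-2-(2-methoxy-2-oxoethyl)-2,4-dimethyl-3-(3-oxobutyl)cyclohexyl]-2-methylpropanoate | CC(=O)CC[C@H]1[C@](C)(CC(=O)OC)[C@@H](C(C)(C)C(=O)OC)CC[C@]1(C)O | intermediate
14 | methyl 2-[(1S,2R,3S,4S)-4-hydroxy-3-(3-hydroxy-3-methylpent-4-en-1-yl)-2-(2-methoxy-2-oxoethyl)-2,4-dimethylcyclohexyl]-2-methylpropanoate (both epimers at the side-chain carbinol) | C=CC(C)(O)CC[C@H]1[C@](C)(CC(=O)OC)[C@@H](C(C)(C)C(=O)OC)CC[C@]1(C)O | intermediate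
15 | methyl 2-[(2R,4aS,5R,6S,8aS)-2-ethenyl-5-(2-methoxy-2-oxoethyl)-2,5,8a-trimethyl-3,4,4a,5,6,7,8,8a-octahydro-2H-chromen-6-yl]-2-methylpropanoate | C=C[C@@]1(C)CC[C@H]2[C@](C)(CC(=O)OC)[C@@H](C(C)(C)C(=O)OC)CC[C@]2(C)O1 | intermediate
16 | 2-[(2R,4aS,5R,6S,8aS)-2-ethenyl-6-(1-methoxy-2-methyl-1-oxopropan-2-yl)-2,5,8a-trimethyl-3,4,4a,5,6,7,8,8a-octahydro-2H-chromen-5-yl]acetic acid | C=C[C@@]1(C)CC[C@H]2[C@](C)(CC(=O)O)[C@@H](C(C)(C)C(=O)OC)CC[C@]2(C)O1 | target

**Step count**

Total steps: 9. Longest linear sequence: 9.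

**Steps most likely to fail**

Step 6 is the largest risk. The acyclic C10 radical has no strong bias between Me and CH2CO2Me, so the C10 ratio may be close to 1:1. The hindered ester on C4 can also trap a C10 cation as a γ-lactone, and hydrogen-atom transfer may start at the trisubstituted alkene.

Step 3 is the second risk: a tertiary, weakly activated α-bromo ester may couple slowly or with low ee. The fallback sets out from 5 and comes back at 7, with the polarity reversed. Methyl isobutyrate (LDA, TMSCl) gives [(1-methoxy-2-methylprop-1-en-1-yl)oxy]trimethylsilane F1. The enamine of 5, with the same imidazolidinone, is oxidised with ceric ammonium nitrate (NaHCO3, DME, −20 °C), and the enamine radical cation is attacked by the closed-shell ketene acetal.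

Step 5 is the third risk: boron may go to the terminal carbon of this hindered alkyne, and the β,γ-alkene may move into conjugation under the basic coupling. The fallback sets out from 8 and comes back at 11. Bromoboration with B-bromo-9-BBN followed by AcOH gives methyl (3R,6E)-3-(1-bromoethenyl)-2,2,6-trimethyl-10-oxoundec-6-enoate F2. This is coupled (Pd(dba)2/Q-phos, THF, rt) with the Reformatsky reagent made in the flask from 9 and zinc.

**Further compounds**

F1 | step 3 | [(1-methoxy-2-methylprop-1-en-1-yl)oxy]trimethylsilane | COC(O[Si](C)(C)C)=C(C)C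
F2 | step 5 | methyl (3R,6E)-3-(1-bromoethenyl)-2,2,6-trimethyl-10-oxoundec-6-enoate | C=C(Br)[C@@H](C(C)(C)C(=O)OC)CC/C(C)=C/CCC(C)=O
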